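The red run, at 2.4 M with 1.05 equiv of reagent, has the same equivalents as the new flask at a higher concentration, so I reckoned from it.

| flask | starting material | reagent | remark | time |
|---|---|---|---|---|
| blue | 1.6 M | 0.70 equiv | run made earlier |  |
| grey | 1.6 M | 1.6 equiv | run made earlier |  |
| red | 2.4 M | 1.05 equiv | run made earlier |  |
| flask | 1.6 M | 1.05 equiv |  | 40 min |

- blue (time / min: mono adduct / %): 3.00: 14.0; 6.00: 20.2; 12.0: 24.4; 20.0: 25.3; 40.0: 25.6
- grey (time / min: mono adduct / %): 3.00: 26.2; 6.00: 30.7; 12.0: 29.1; 20.0: 23.8; 40.0: 14.2
- red (time / min: mono adduct / %): 3.00: 23.2; 6.00: 28.1; 12.0: 28.3; 20.0: 26.3; 40.0: 22.6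

(readings scatter by 0.3 percentage points)



- the moment within 40 min at which there is most mono adduct
- the amount of mono adduct, in percent of the starting material charged, at that time
- the first time at which mono adduct reaches 14 %, in the same percent, in min

If every step is second order overall, equal equivalents make each rate, in percent of the charge, scale with the charged concentration. The flask should then retrace red's curve at the same heights, with its clock slowed by 1.50. I call this ratio of charged concentrations at equal equivalents the stretch factor.

My first doubt was a first-order loss of mono adduct, whose rate does not stretch and which should show as a fall once blue flattens. Yet blue's readings rose by 0.3 percentage points between 20.0 min and 40.0 min, about the scatter, so I kept the rule.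

Red's readings at 6.00 min and 12.0 min differ by 0.2 points, less than the scatter, so I put red's top at their midpoint, 9.00 min, which stretches to 13.5 min in the flask. But both readings may lie on the shoulders, so I expected the top above them. The curvature between the slopes before and after them adds 0.74 points, giving a height of 28.9 %. Those slopes lie far from the top, so this correction is rough.

The forecast gave 14 min (10 min to 20 min) for the time of the top, 27.5 % (26 % to 29 %) for its height and 1.9 min (1.6 min to 2.2 min) for reaching 14 %, saying “its timescale is about 1.5 times longer”. We differed on the time, mine being earlier, and on the height, mine being higher. For the time of reaching 14 % I took the forecast's figure.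

The flask peaked at 12.8 min with 28.7 % mono adduct and reached 14 % at 1.66 min, each inside the forecast's range.

    starting material + reagent → mono adduct (k = 0.00120 M⁻¹ s⁻¹)
    starting material + reagent → other mono adduct (k = 5.30 × 10⁻⁴ M⁻¹ s⁻¹)
    reagent + mono adduct → bis adduct (k = 8.70 × 10⁻⁴ M⁻¹ s⁻¹)
    reagent + other mono adduct → bis adduct (k = 3.70 × 10⁻⁵ M⁻¹ s⁻¹)
    2 starting material → homo dimer (k = 3.60 × 10⁻⁴ M⁻¹ s⁻¹)

At 3.47 min the flask made mono adduct 3.38 times as fast as it used it up, each step taken net, and at 40.0 min the same ratio stood at 0.405, so the two rates cross at the peak, which the stretch factor puts at 8.51 min on red's clock. The same flask read at 1.5 h stands at 60.0 min on that clock and holds 21.2 % mono adduct, less than the 22.6 % red showed at 40.0 min.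

The readings are calculated for substances that don't exist.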